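4 questions lay open on 3 flasks, each charged with 0.0143 M of partner B against Wednesday's 0.029 M; ochre and blue also spent time at 110 °C against Wednesday's 125 °C.

all flasks: starting material 0.013 M; partner A 0.0195 M
- Wednesday's: partner B 0.029 M; protic impurity 3.9 mM; temperature 125 °C; run made earlier
- ochre: partner B 0.0143 M; protic impurity 3.90 mM; at 110 °C until 10 min, from then on at 125 °C; time 15 min
- green: partner B 0.0143 M; protic impurity 3.90 mM; temperature 125 °C; time 15 min
- blue: partner B 0.0143 M; protic impurity 3.90 mM; temperature 110 °C; time 15 min

- Wednesday's (time / min: target / %, starting material / %): 0.417: 1.1, 60.8; 1.00: 1.7, 41.7; 2.00: 6.2, 28.1; 3.00: 10.8, 22.6; 5.00: 19.4, 16.1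

(each reading ± 0.5 percentage points)

- what was read earlier has a scatter of 0.5 percentage points, one standard deviation
- a reading or a percentage of target counts all its forms, free or not
- the earlier runs do not show what temperature does; that part of a forecast is a guess

* the flask that comes out highest in amount of target, in percent of the starting material charged, or "all alike" when all lie within 1.5 percentage points (ochre / green / blue / all alike)
* target at the end, in percent of the starting material charged, ochre
* target at the end, in percent of the starting material charged, green
* target at the end, in percent of the starting material charged, blue

Wednesday's starting material seemed at odds with itself: it fell from the full charge to 60.8% by 0.417 min, yet lost 6.5 percentage points over the last 2.00 min. I compared the two stretches by the fraction left, with r the fall of its logarithm per minute: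

first stretch: r = 1.19 min⁻¹
last stretch: r = 0.170 min⁻¹

That is a factor of 7.00. I supposed that protic impurity quickly takes its own charge of starting material. The remainder is the free share w, the part of the starting material charged that protic impurity leaves for partner B:

w = 1 − (protic impurity charged)/(starting material charged) = 70.0%

Counted from w, the first stretch gave r = 0.338 min⁻¹, and the factor shrank to 1.99.

For the end of green I took the logarithm L of w over Wednesday's starting material at its last reading, and assumed that L scales with the partner B charged:

Wednesday's: L = 1.47
green: L = 0.725
green, starting material left: 33.9%
green, my estimate of starting material passing toward target: C = 36.1%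

The forecast named green, with 18% for ochre, 30% for green and 11% for blue, on this ground: “about 65% sits in an intermediate”.

The flasks gave 14.8% in ochre, 17.8% in green and 10.0% in blue, so green came highest.

    starting material + partner B → open intermediate (k = 16.0 M⁻¹ min⁻¹, Ea = 45.0 kJ mol⁻¹)
    partner B + partner A → second intermediate (k = 18.0 M⁻¹ min⁻¹, Ea = 82.0 kJ mol⁻¹)
    open intermediate + second intermediate → target (k = 3.70 M⁻¹ min⁻¹, Ea = 84.0 kJ mol⁻¹)
    2 second intermediate → homo product (k = 0.550 M⁻¹ min⁻¹, Ea = 82.0 kJ mol⁻¹)
    starting material + protic impurity → quenched substrate (k = 140 M⁻¹ min⁻¹, Ea = 46.0 kJ mol⁻¹)
    crystals ⇌ target, rate k6*(cs6 - [target]) while solid is left; crystals form when [target] > cs6 (solubility = 0.140 mM, k = 14.0 min⁻¹)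
    (constants at 110 °C)

Green's starting material, open intermediate and target summed to 70.0% against w = 70.0%. A neighbour of green charged with 0.052 M of starting material had a free share of 92.5%, and it held 92.5% in those forms. My 33.9% of starting material left ran lower than green's 42.1%. Green had not come to rest at 15.0 min, though partner B, the limiting reagent, stood at 0.00937% of its charge. By 150 min green's starting material still stood at 42.1%, open intermediate had fallen from 10.1% to 0.284%, and target had gained 9.8 points, reaching 27.6%.

(The earlier runs and the new flask were computed for substances that don't exist; noise was put on by code.)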